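The data come from a simulation from invented constants, noise included.

At 12.0 s, the first reading of the noon run, left-handed substrate reads 0% and left-handed product 49.5%, while right-handed substrate still reads 43.8%. At 25.0 s right-handed substrate reads 33.6% at noon and 34.2% in the spring run, which had more impurity.

| setting | noon | spring | flask |
|---|---|---|---|
| left-handed substrate | 2 mM | 2 mM | 2.0 mM |
| right-handed substrate | 2 mM | 2 mM | 2.0 mM |
| gas | 0.37 mM (held) | 0.37 mM (held) | 0.37 mM (held) |
| precatalyst | 50 µM | 50 µM | 50 µM |
| impurity | 4.2 µM | 6.2 µM | 8.3 µM |
| remark | run made earlier | run made earlier |  |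
| time |  |  | 2.5 min |

- noon (time / s: right-handed substrate / %, left-handed substrate / %, left-handed product / %): 12.0: 43.8, 0, 49.5; 25.0: 33.6, 0, 49.8; 40.0: 24.1, 0.4, 49.3; 50.0: 20.6, 0, 50.4; 60.0: 15.3, 0.2, 48.9; 80.0: 9.1, 0.1, 49.6; 90.0: 8.5, 0.6, 49.6
- spring (time / s: right-handed substrate / %, left-handed substrate / %, left-handed product / %): 10.0: 46.0, 0.3, 50.4; 15.0: 41.5, 1.3, 51.1; 25.0: 34.2, 0, 50.2; 40.0: 24.9, 0, 50.4; 50.0: 19.9, 0.5, 49.1; 80.0: 11.0, 0.6, 49.2; 90.0: 7.8, 0, 50.7

(standard deviation of a reading: 0.5 percentage points)

- whether the excess of right-handed substrate over left-handed substrate among what is left of the two reaches 95% by 2.5 min (no / yes)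
- the highest excess of right-handed substrate over left-handed substrate among what is left of the two up to 2.5 min

- free catalyst is single-handed; left-handed substrate and right-handed substrate are mirror images of each other, charged as a racemate, each of them at the stated concentration
- at the start none of the gas is in solution

In the flask, 8.3 µM of impurity against 50 µM of precatalyst leaves 0.834 as the working share, the part of the catalyst still working if each impurity takes one for good. By my reckoning it scales both substrates' rates alike, so it stretches the clock and leaves their selectivity factor, the ratio of the two rate constants, unchanged. The noon readings give a right-handed fall of 0.0238 /s between 25.0 s and 80.0 s. Noon's working share is 0.916, so a full share would give 0.0259 /s, and the flask 0.0216 /s. The flask's clock runs slower than noon's, so by this reckoning what noon showed at its first reading comes in the flask at about 13.2 s. Taking noon's reading at 25.0 s as a rough start for the flask, I reckon about 2.26% of right-handed substrate at 2.5 min, so I expect the excess to pass 95% early and stay near complete. The working share rests on one impurity taking one catalyst, though, and left-handed substrate already read 0% at noon's first reading and 0.3% at the spring run's first.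

The forecast says yes, with a top of 99.9%: the excess “passes 95% early and stays near 100%”.

The flask gives yes, with a top of 100%.

    partner + free catalyst + left-handed substrate → free catalyst + left-handed product (k = 9.98 × 10⁷ /M²/s)
    partner + free catalyst + right-handed substrate → free catalyst + right-handed product (k = 1.30 × 10⁶ /M²/s)
    gas ⇌ partner, rate k3*(csat - [partner]) (kL = 16.6 /s)
    precatalyst → free catalyst (k = 0.161 /s)
    free catalyst + impurity → spent catalyst (k = 7.03 × 10⁶ /M/s)

In the flask at 1.25 min, free catalyst stands at 83.4% of the catalyst charged, beside spent catalyst at 16.6% and precatalyst at 0%, which matches the working share 0.834. The spring run's working share is 0.876, so carrying its reading at 25.0 s forward at 0.0227 /s gives 7.83% of right-handed substrate at 90.0 s, where the reading is 7.8%.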